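The only ring of the target, its benzene ring, is built from a 2-pyrone and an alkyne instead of by brominating a phenol. Ring atoms C5(H)–C6(Br)–C1(O)–C2(Br) map onto C6–C5–C4–C3 of a 3,5-dibromo-4-methoxy-2-pyrone. C3(Br)–C4 and the exocyclic carbon map onto a 3-bromopropiolate ester. The key step exploits this contiguous H/Br/O/Br array and the adjacent Br/C pair: one thermal [4+2] cycloaddition with loss of CO2 should deliver the pentasubstituted arene, including the bromine meta to oxygen that phenol-directed bromination cannot place. Ether cleavage and ester reduction then complete the target.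

Key step: step 6

Remark on the chemistry: the hydroxypyrones are written as their 4-hydroxy-2-pyrone tautomers, and the transient bridged cycloadduct is racemic.

Step 1
Reactants: 1 diethyl 3-oxopentanedioate; 2 triethyl orthoformate
Product: 4 ethyl 4-hydroxy-2-oxo-2H-pyran-5-carboxylate, via diethyl 2-(ethoxymethylene)-3-oxopentanedioate 3 (not isolated)
Conditions: Ac2O (2.2 equiv), 125 °C, distil off volatiles; then 2 M aq. HCl, rt
Reagents that add atoms: water (O)
Why: Ethoxymethylenation (Claisen-type condensation of an orthoester with an active methylene, Ac2O removing the ethanol) gives the push–pull enol ether, which aqueous acid hydrolyses to the hydroxymethylene enol whose oxygen closes the six-membered lactone onto the remote ester (6-exo-trig lactonisation), the product settling as the stabilised 4-hydroxy-2-pyrone tautomer.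

Step 2
Reactants: 4 ethyl 4-hydroxy-2-oxo-2H-pyran-5-carboxylate
Product: 6 4-hydroxy-2H-pyran-2-one, via 4-hydroxy-2-oxo-2H-pyran-5-carboxylic acid 5 (not isolated)
Conditions: H2SO4 (90% aq.), 130 °C; then ice-water
Reagents that add atoms: none
Why: Acid-mediated ester cleavage and decarboxylation: the liberated acid is a beta-keto acid once C5 is protonated (C5 being an alpha carbon of the 4-pyranone tautomer), so it loses CO2 under the same strongly acidic, water-poor conditions that deacylate 3-acyl-4-hydroxy-2-pyrones without opening the lactone.

Step 3
Reactants: 6 4-hydroxy-2H-pyran-2-one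
Product: 7 4-methoxy-2H-pyran-2-one
Conditions: Me2SO4 (1.2 equiv), K2CO3, acetone, reflux
Reagents that add atoms: dimethyl sulfate (COS(=O)(=O)OC)
Why: Williamson-type O-methylation of the acidic enol (a vinylogous carboxylic acid) with a hard electrophile and carbonate in acetone, conditions under which 4-hydroxy-2-pyrones are alkylated on the 4-oxygen rather than on the lactone carbonyl oxygen or on C3.

Step 4
Reactants: 7 4-methoxy-2H-pyran-2-one
Product: 9 3,5-dibromo-4-methoxy-2H-pyran-2-one, via 3-bromo-4-methoxy-2H-pyran-2-one 8 (not isolated)
Conditions: Br2 (2.3 equiv), NaOAc (2.5 equiv), AcOH, rt then 60 °C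
Reagents that add atoms: bromine (BrBr)
Why: Electrophilic bromination with substitution: C3, the alpha carbon of the beta-methoxy enoate, reacts first and C5, the beta carbon of the ring enol ester O1–C6=C5, second, while acetate takes up HBr so that the methyl enol ether is not cleaved.

Step 5
Reactants: 10 methyl propiolate
Product: 11 methyl 3-bromopropiolate
Conditions: NBS (1.15 equiv), AgNO3 (0.1 equiv), acetone, rt
Reagents that add atoms: N-bromosuccinimide (O=C1CCC(=O)N1Br)
Why: Silver-catalysed electrophilic bromination of a terminal alkyne: AgNO3 forms the silver acetylide reversibly and NBS brominates it, the standard mild route to 1-bromoalkynes that leaves the ester untouched.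

Step 6
Reactants: 9 3,5-dibromo-4-methoxy-2H-pyran-2-one; 11 methyl 3-bromopropiolate
Product: 13 methyl 2,3,5-tribromo-4-methoxybenzoate, via bridged lactone cycloadduct 12 (not isolated)
Conditions: 11 (3 equiv, added in portions), BHT (cat.), PhMe, sealed tube, 130 °C
Reagents that add atoms: none
Why: The pyrone reacts as the 4π diene across C3–C6 and the bromoynoate as the 2π partner in a concerted, asynchronous, suprafacial Diels–Alder reaction whose two new sigma bonds (pyrone C3 to the bromine-bearing alkyne carbon, pyrone C6 to the ester-bearing alkyne carbon) close a six-membered carbocycle inside a 2-oxabicyclo[2.2.2]octadienone by intermolecular [4+2] closure. That bridged lactone then undergoes retro-[4+2] loss of CO2, which turns the new carbocycle into the benzene ring and makes the sequence irreversible. The closest known reaction type is the thermal 2-pyrone–alkyne cycloaddition/decarboxylation to arenes, known for brominated 2-pyrones and for ynoates, and methyl 3-bromopropiolate is an established thermal dienophile toward furans. The two bridgehead stereocentres of 12 arise as a racemate whose relative configuration is dictated by the bridge and are erased on aromatisation, so no stereocontrol is needed. Regioselectivity is the only requirement: the 4-methoxy group (donor on an inner diene carbon) and the ring oxygen on C6 both enlarge the HOMO coefficient at pyrone C3, which should pair with the electrophilic beta carbon of the ynoate, the C–Br carbon, and so place the ester para to methoxy. Working against this are the contact between two bromine-bearing carbons, modest because one is sp-hybridised, and the acceptor groups on C3; excess dienophile added in portions and a radical inhibitor offset its thermal lability.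

Step 7
Reactants: 13 methyl 2,3,5-tribromo-4-methoxybenzoate
Product: 14 methyl 2,3,5-tribromo-4-hydroxybenzoate
Conditions: BBr3 (2 equiv), CH2Cl2, −78 to 0 °C; then H2O
Reagents that add atoms: none
Why: Lewis-acid-mediated aryl methyl ether cleavage: BBr3 binds the out-of-plane, di-ortho-flanked methoxy oxygen and bromide removes the methyl group by SN2 attack, which at or below 0 °C is faster than attack on the methyl ester and does not touch aryl C–Br bonds.

Step 8
Reactants: 14 methyl 2,3,5-tribromo-4-hydroxybenzoate
Product: 15 2,3,6-tribromo-4-(hydroxymethyl)phenol
Conditions: i-Bu2AlH (4 equiv), CH2Cl2, −78 to 0 °C; then aq. potassium sodium tartrate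
Reagents that add atoms: none
Why: Ester reduction by an aluminium hydride: i-Bu2AlH first makes the aluminium phenoxide and then delivers two hydrides to the ester to give the benzylic alkoxide, and as an electrophilic hydride at or below 0 °C it leaves aryl bromides alone, the neutral tartrate work-up avoiding acid-promoted quinone methide formation.

Compound list
1 | diethyl 3-oxopentanedioate | CCOC(=O)CC(=O)CC(=O)OCC | starting material
2 | triethyl orthoformate | CCOC(OCC)OCC | starting material
3 | diethyl 2-(ethoxymethylene)-3-oxopentanedioate (E/Z mixture, not isolated) | CCOC=C(C(=O)OCC)C(=O)CC(=O)OCC | intermediate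
4 | ethyl 4-hydroxy-2-oxo-2H-pyran-5-carboxylate | CCOC(=O)C1=COC(=O)C=C1O | intermediate
5 | 4-hydroxy-2-oxo-2H-pyran-5-carboxylic acid (not isolated) | OC(=O)C1=COC(=O)C=C1O | intermediate
6 | 4-hydroxy-2H-pyran-2-one | O=C1C=C(O)C=CO1 | intermediate
7 | 4-methoxy-2H-pyran-2-one | COC1=CC(=O)OC=C1 | intermediate
8 | 3-bromo-4-methoxy-2H-pyran-2-one (not isolated) | COC1=C(Br)C(=O)OC=C1 | intermediate
9 | 3,5-dibromo-4-methoxy-2H-pyran-2-one | COC1=C(Br)C(=O)OC=C1Br | intermediate
10 | methyl propiolate | C#CC(=O)OC | starting material
11 | methyl 3-bromopropiolate | BrC#CC(=O)OC | intermediate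
12 | bridged lactone cycloadduct, methyl 4,5,7-tribromo-8-methoxy-3-oxo-2-oxabicyclo[2.2.2]octa-5,7-diene-6-carboxylate (racemic, bridgehead configurations tied to each other by the bridge, not isolated) | O=C1OC2C(Br)=C(OC)C1(Br)C(Br)=C2C(=O)OC | intermediate
13 | methyl 2,3,5-tribromo-4-methoxybenzoate | COC(=O)c1cc(Br)c(OC)c(Br)c1Br | intermediate
14 | methyl 2,3,5-tribromo-4-hydroxybenzoate | COC(=O)c1cc(Br)c(O)c(Br)c1Br | intermediate
15 | 2,3,6-tribromo-4-(hydroxymethyl)phenol | OCc1cc(Br)c(O)c(Br)c1Br | target

Total step count: 8 steps.
Longest linear sequence: 7 steps (steps 1, 2, 3, 4, 6, 7, 8); step 5 is a one-step branch.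

Steps most likely to fail

1. Step 6. The diene termini may pair with the alkyne carbons the wrong way round, or the bromoalkyne may decompose thermally before it adds. The fallback sets out from 9 and 10. Heating 9 with an excess of the thermally robust methyl propiolate 10 (PhMe or xylene, sealed tube, 130–150 °C) should give, through the bridged lactone methyl 4,7-dibromo-8-methoxy-3-oxo-2-oxabicyclo[2.2.2]octa-5,7-diene-6-carboxylate F1 and loss of CO2, methyl 3,5-dibromo-4-methoxybenzoate F2. Here the unhindered and more electrophilic terminal alkyne carbon joins pyrone C3, so sterics and electronics point the same way. The two remaining ring hydrogens of F2 are equivalent, and each is flanked by the ester and a bromine. Directed magnesiation with (2,2,6,6-tetramethylpiperidin-1-yl)magnesium chloride–lithium chloride, TMPMgCl·LiCl (THF, −20 °C), should therefore give [2,4-dibromo-3-methoxy-6-(methoxycarbonyl)phenyl]magnesium chloride F3. Quenching F3 with BrCl2C–CCl2Br installs the third bromine and comes back to the route at 13.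

2. Step 4. The second bromination may stall at the monobromide, or bromine may attack C3 again with loss of the O-methyl group. The fallback sets out from 7 and 11 and defers the last bromine to the phenol stage. Monobromination of 7 (NBS, 1.05 equiv, MeCN, rt) gives 8, which is isolated this time. Cycloaddition of 8 with 11 under the conditions of step 6 should give, through the bridged lactone methyl 4,5-dibromo-8-methoxy-3-oxo-2-oxabicyclo[2.2.2]octa-5,7-diene-6-carboxylate F4 and loss of CO2, methyl 2,3-dibromo-4-methoxybenzoate F5. BBr3 (CH2Cl2, −78 to 0 °C) then gives methyl 2,3-dibromo-4-hydroxybenzoate F6. Phenol-directed electrophilic bromination of F6 (Br2, 1.05 equiv, AcOH, rt) can only occur at the one free ortho position, since para is blocked by the ester, and comes back to the route at 14.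

3. Step 8. Hydride delivery to the ester may be slow once the para aluminium phenoxide has formed, and forcing conditions could cause C–Br hydrogenolysis or over-reduction of the benzylic C–O bond through a quinone methide. The fallback sets out from 14. Saponification (LiOH, THF/H2O, 50 °C; then dilute HCl) gives 2,3,5-tribromo-4-hydroxybenzoic acid F7. Chemoselective reduction of the carboxylic acid with BH3·THF (THF, 0 °C to rt; MeOH quench) comes back to the route at 15.

Further compounds
F1 | step 6 | methyl 4,7-dibromo-8-methoxy-3-oxo-2-oxabicyclo[2.2.2]octa-5,7-diene-6-carboxylate (racemic, transient) | O=C1OC2C(Br)=C(OC)C1(Br)C=C2C(=O)OC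
F2 | step 6 | methyl 3,5-dibromo-4-methoxybenzoate | COC(=O)c1cc(Br)c(OC)c(Br)c1
F3 | step 6 | [2,4-dibromo-3-methoxy-6-(methoxycarbonyl)phenyl]magnesium chloride | COC(=O)c1cc(Br)c(OC)c(Br)c1[Mg]Cl
F4 | step 4 | methyl 4,5-dibromo-8-methoxy-3-oxo-2-oxabicyclo[2.2.2]octa-5,7-diene-6-carboxylate (racemic, transient) | O=C1OC2C=C(OC)C1(Br)C(Br)=C2C(=O)OC
F5 | step 4 | methyl 2,3-dibromo-4-methoxybenzoate | COC(=O)c1ccc(OC)c(Br)c1Br
F6 | step 4 | methyl 2,3-dibromo-4-hydroxybenzoate | COC(=O)c1ccc(O)c(Br)c1Br
F7 | step 8 | 2,3,5-tribromo-4-hydroxybenzoic acid | OC(=O)c1cc(Br)c(O)c(Br)c1Br
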